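**Retrosynthetic overview**

1. Numbering used below: C1 (CH–O‑isobutyryl), C2–C3 (CH2CH2), C4(C15H2OH)=C5, C6 (CH–O of the methylene lactone), C7, C8 (CH–O of the butenolide), C9=C10, C11(=C13H2)–C12(=O), C14 (butenolide C=O).
2. Target ⇐ desilylation ⇐ one‑flask rhodium‑then‑ruthenium relay on an acyclic alkynyl acrylic acid: the C14 carboxyl oxygen is joined to C8 by branched‑selective acid‑to‑alkyne addition (eleven‑membered lactone), then C9=C10 is made by ring‑closing metathesis (butenolide and ten‑membered carbocycle at once).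
3. Enabling feature: the butenolide ring O–C14(=O)–C10=C9–C8 is a cyclised branched allyl acrylate. Its γ‑carbon C8 is the propargylic CH2 of a C8H2–C9≡CH unit in the precursor, and C9=C10 lies in a five‑membered ring, so the C8–C9–C10 bridge of the ten‑membered ring closes with five‑ring kinetics.
4. Seco acid ⇐ C1–C10 by a catalyst‑controlled Morita–Baylis–Hillman reaction on a C1 aldehyde; C4=C5 ⇐ E‑selective Wittig reaction of an α‑formyl ylide (C1–C4, C15) with the C5 aldehyde of the lactone core.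
5. Lactone core ⇐ (S)‑5‑(hydroxymethyl)furan‑2(5H)‑one: anti conjugate allylation (C7), anti Mannich reaction (masked C11=C13), allyl → propargyl. Ring order: methylene lactone (chiral pool) → eleven‑membered lactone → butenolide plus ten‑membered ring.

Key step: step 18

Remark (assumption on the chemistry): the (R,R) antipode of DIOP is taken to give the (8R) ester, by analogy with its sense of induction in intermolecular acid–alkyne couplings; if the sense is opposite, (S,S)‑DIOP is used instead.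
Remark: compounds 1 and 12 are taken as commercial.

**Route**

Step 1
Reactants: 1 (S)‑5‑(hydroxymethyl)furan‑2(5H)‑one
Product: 2 (S)‑5‑{[(tert‑butyldimethylsilyl)oxy]methyl}furan‑2(5H)‑one
Conditions: TBSCl, imidazole, DMF, 0 °C to rt
Reagents that add atoms: tert‑butyldimethylsilyl chloride, CC(C)(C)[Si](C)(C)Cl
Why: Imidazole‑mediated silylation of a primary alcohol; the stereocentre is not touched.

Step 2
Reactants: 2 (S)‑5‑{[(tert‑butyldimethylsilyl)oxy]methyl}furan‑2(5H)‑one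
Product: 4 (4S,5S)‑4‑allyl‑5‑{[(tert‑butyldimethylsilyl)oxy]methyl}dihydrofuran‑2(3H)‑one (4,5‑trans), via silyl ketene acetal 3 (not isolated)
Conditions: CH2=CHCH2MgBr, CuBr·SMe2 (20 mol %), Me3SiCl, THF, −78 °C; aq. NH4Cl
Reagents that add atoms: allylmagnesium bromide, C=CC[Mg]Br
Why: Copper‑catalysed, chlorosilane‑accelerated conjugate addition; the allyl group should enter C7 anti to the silyloxymethyl group on C6 of the flat butenolide, which sets the trans relationship, and the enolate is trapped as the silyl ketene acetal.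

Step 3
Reactants: 4 (4S,5S)‑4‑allyl‑5‑{[(tert‑butyldimethylsilyl)oxy]methyl}dihydrofuran‑2(3H)‑one
Product: 6 (3R,4S,5S)‑4‑allyl‑5‑{[(tert‑butyldimethylsilyl)oxy]methyl}‑3‑[(dimethylamino)methyl]dihydrofuran‑2(3H)‑one (all‑trans), via lithium enolate 5 (not isolated)
Conditions: LiN(iPr)2, THF, −78 °C; then CH2=NMe2+ I−, −78 to 0 °C
Reagents that add atoms: N,N‑dimethylmethyleneiminium iodide (Eschenmoser's salt), [I-].C=[N+](C)C
Why: Mannich reaction of the lactone enolate with Eschenmoser's salt; attack anti to the allyl group on C7 should give the 3,4‑trans product, and the β‑amino lactone is a masked α‑methylene lactone that is inert to the nucleophiles and hydrides used later.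

Step 4
Reactants: 6 (3R,4S,5S)‑4‑allyl‑5‑{[(tert‑butyldimethylsilyl)oxy]methyl}‑3‑[(dimethylamino)methyl]dihydrofuran‑2(3H)‑one
Product: 8 (3R,4S,5S)‑5‑{[(tert‑butyldimethylsilyl)oxy]methyl}‑3‑[(dimethylamino)methyl]‑4‑(2‑oxoethyl)dihydrofuran‑2(3H)‑one, via ozonide salt 7 (not isolated)
Conditions: CF3CO2H (1.1 equiv), CH2Cl2, −78 °C, O3; then Me2S, −78 °C to rt; aq. NaHCO3
Reagents that add atoms: ozone, [O-][O+]=O
Why: Ozonolysis of the only C=C bond with reductive cleavage of the ozonide; protonation shields the tertiary amine from ozone.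

Step 5
Reactants: 8 (3R,4S,5S)‑5‑{[(tert‑butyldimethylsilyl)oxy]methyl}‑3‑[(dimethylamino)methyl]‑4‑(2‑oxoethyl)dihydrofuran‑2(3H)‑one
Product: 9 (3R,4S,5S)‑5‑{[(tert‑butyldimethylsilyl)oxy]methyl}‑3‑[(dimethylamino)methyl]‑4‑(prop‑2‑yn‑1‑yl)dihydrofuran‑2(3H)‑one
Conditions: dimethyl (1‑diazo‑2‑oxopropyl)phosphonate, K2CO3, MeOH, 0 °C to rt
Reagents that add atoms: dimethyl (1‑diazo‑2‑oxopropyl)phosphonate, CC(=O)C(=[N+]=[N-])P(=O)(OC)OC
Why: Seyferth–Gilbert homologation with the Ohira–Bestmann reagent turns the aldehyde into the terminal alkyne (C8H2–C9≡CH); the amine‑masked lactone tolerates methoxide, which a free methylene lactone would not.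

Step 6
Reactants: 9 (3R,4S,5S)‑5‑{[(tert‑butyldimethylsilyl)oxy]methyl}‑3‑[(dimethylamino)methyl]‑4‑(prop‑2‑yn‑1‑yl)dihydrofuran‑2(3H)‑one
Product: 10 (3R,4S,5S)‑3‑[(dimethylamino)methyl]‑5‑(hydroxymethyl)‑4‑(prop‑2‑yn‑1‑yl)dihydrofuran‑2(3H)‑one
Conditions: HF·pyridine, THF, 0 °C to rt
Reagents that add atoms: none
Why: Fluoride cleavage of the primary silyl ether under acidic buffering, which should leave the lactone closed.

Step 7
Reactants: 10 (3R,4S,5S)‑3‑[(dimethylamino)methyl]‑5‑(hydroxymethyl)‑4‑(prop‑2‑yn‑1‑yl)dihydrofuran‑2(3H)‑one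
Product: 11 (2S,3S,4R)‑4‑[(dimethylamino)methyl]‑5‑oxo‑3‑(prop‑2‑yn‑1‑yl)tetrahydrofuran‑2‑carbaldehyde
Conditions: Dess–Martin periodinane, NaHCO3, CH2Cl2, 0 °C; used crude
Reagents that add atoms: none
Why: Dess–Martin oxidation under buffered, non‑basic conditions, chosen so that the α‑acyloxy aldehyde centre C6 is not epimerised.

Step 8
Reactants: 12 2‑(3‑chloropropyl)‑1,3‑dioxolane
Product: 13 [3‑(1,3‑dioxolan‑2‑yl)propyl]triphenylphosphonium iodide
Conditions: PPh3, NaI, MeCN, reflux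
Reagents that add atoms: triphenylphosphine, c1ccc(cc1)P(c1ccccc1)c1ccccc1; sodium iodide, [Na+].[I-]
Why: Finkelstein‑assisted SN2 quaternisation of triphenylphosphine by a primary halide.

Step 9
Reactants: 13 [3‑(1,3‑dioxolan‑2‑yl)propyl]triphenylphosphonium iodide
Product: 15 4‑(1,3‑dioxolan‑2‑yl)‑2‑(triphenyl‑λ5‑phosphanylidene)butanal, via phosphorus ylide 14 (not isolated)
Conditions: KOtBu (2.1 equiv), THF, 0 °C; then HCO2Et, 0 °C to rt
Reagents that add atoms: ethyl formate, CCOC=O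
Why: C‑acylation of a non‑stabilised phosphorus ylide by ethyl formate; the second equivalent of base removes the now acidic proton to give the stabilised α‑formyl ylide.

Step 10
Reactants: 11 (2S,3S,4R)‑4‑[(dimethylamino)methyl]‑5‑oxo‑3‑(prop‑2‑yn‑1‑yl)tetrahydrofuran‑2‑carbaldehyde; 15 4‑(1,3‑dioxolan‑2‑yl)‑2‑(triphenyl‑λ5‑phosphanylidene)butanal
Product: 16 (E)‑4‑(1,3‑dioxolan‑2‑yl)‑2‑{[(2S,3S,4R)‑4‑[(dimethylamino)methyl]‑5‑oxo‑3‑(prop‑2‑yn‑1‑yl)tetrahydrofuran‑2‑yl]methylidene}butanal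
Conditions: toluene, 70 °C
Reagents that add atoms: none
Why: Wittig reaction of a stabilised α‑substituted formyl ylide, which is E‑selective (formyl group trans to C6); this places C3 cis to C6 across C4=C5 as the target requires.

Step 11
Reactants: 16 (E)‑4‑(1,3‑dioxolan‑2‑yl)‑2‑{[(2S,3S,4R)‑4‑[(dimethylamino)methyl]‑5‑oxo‑3‑(prop‑2‑yn‑1‑yl)tetrahydrofuran‑2‑yl]methylidene}butanal
Product: 17 (3R,4S,5S)‑3‑[(dimethylamino)methyl]‑5‑[(1E)‑4‑(1,3‑dioxolan‑2‑yl)‑2‑(hydroxymethyl)but‑1‑en‑1‑yl]‑4‑(prop‑2‑yn‑1‑yl)dihydrofuran‑2(3H)‑one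
Conditions: NaBH4, CeCl3·7H2O, MeOH, −40 °C
Reagents that add atoms: none
Why: Luche 1,2‑reduction of the enal; the lactone is not reduced at this temperature and the masked methylene lactone cannot undergo conjugate reduction.

Step 12
Reactants: 17 (3R,4S,5S)‑3‑[(dimethylamino)methyl]‑5‑[(1E)‑4‑(1,3‑dioxolan‑2‑yl)‑2‑(hydroxymethyl)but‑1‑en‑1‑yl]‑4‑(prop‑2‑yn‑1‑yl)dihydrofuran‑2(3H)‑one
Product: 18 (3R,4S,5S)‑5‑[(1E)‑2‑{[(tert‑butyldiphenylsilyl)oxy]methyl}‑4‑(1,3‑dioxolan‑2‑yl)but‑1‑en‑1‑yl]‑3‑[(dimethylamino)methyl]‑4‑(prop‑2‑yn‑1‑yl)dihydrofuran‑2(3H)‑one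
Conditions: TBDPSCl, imidazole, DMF, rt
Reagents that add atoms: tert‑butyldiphenylsilyl chloride, CC(C)(C)[Si](Cl)(c1ccccc1)c1ccccc1
Why: Silylation of the primary allylic alcohol (C15) with a group that survives the aqueous acid of step 14.

Step 13
Reactants: 18 (3R,4S,5S)‑5‑[(1E)‑2‑{[(tert‑butyldiphenylsilyl)oxy]methyl}‑4‑(1,3‑dioxolan‑2‑yl)but‑1‑en‑1‑yl]‑3‑[(dimethylamino)methyl]‑4‑(prop‑2‑yn‑1‑yl)dihydrofuran‑2(3H)‑one
Product: 20 (4S,5R)‑5‑[(1E)‑2‑{[(tert‑butyldiphenylsilyl)oxy]methyl}‑4‑(1,3‑dioxolan‑2‑yl)but‑1‑en‑1‑yl]‑3‑methylene‑4‑(prop‑2‑yn‑1‑yl)dihydrofuran‑2(3H)‑one (4,5‑trans), via quaternary ammonium iodide 19 (not isolated)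
Conditions: MeI, CH2Cl2, rt; evaporate; then NaHCO3, CH2Cl2/H2O, rt
Reagents that add atoms: none
Why: N‑methylation followed by E1cB (Hofmann‑type) loss of trimethylamine from the Mannich base unmasks the C11=C13 methylene; the C11 stereocentre disappears and C6/C7 are not affected.

Step 14
Reactants: 20 (4S,5R)‑5‑[(1E)‑2‑{[(tert‑butyldiphenylsilyl)oxy]methyl}‑4‑(1,3‑dioxolan‑2‑yl)but‑1‑en‑1‑yl]‑3‑methylene‑4‑(prop‑2‑yn‑1‑yl)dihydrofuran‑2(3H)‑one
Product: 21 (4S,5R)‑5‑[(1E)‑2‑{[(tert‑butyldiphenylsilyl)oxy]methyl}‑5‑oxopent‑1‑en‑1‑yl]‑3‑methylene‑4‑(prop‑2‑yn‑1‑yl)dihydrofuran‑2(3H)‑one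
Conditions: 1 M HCl, THF, 40 °C
Reagents that add atoms: water, O
Why: Acid‑catalysed hydrolysis of the dioxolane frees the C1 aldehyde; the primary tert‑butyldiphenylsilyl ether and the methylene lactone are stable to dilute acid.

Step 15
Reactants: 21 (4S,5R)‑5‑[(1E)‑2‑{[(tert‑butyldiphenylsilyl)oxy]methyl}‑5‑oxopent‑1‑en‑1‑yl]‑3‑methylene‑4‑(prop‑2‑yn‑1‑yl)dihydrofuran‑2(3H)‑one
Product: 22 1,1,1,3,3,3‑hexafluoropropan‑2‑yl (3S,6E)‑6‑{[(tert‑butyldiphenylsilyl)oxy]methyl}‑3‑hydroxy‑2‑methylene‑7‑[(2R,3S)‑4‑methylene‑5‑oxo‑3‑(prop‑2‑yn‑1‑yl)tetrahydrofuran‑2‑yl]hept‑6‑enoate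
Conditions: 1,1,1,3,3,3‑hexafluoroisopropyl acrylate, α‑isocupreine (10 mol %), DMF, −55 °C
Reagents that add atoms: 1,1,1,3,3,3‑hexafluoroisopropyl acrylate, C=CC(=O)OC(C(F)(F)F)C(F)(F)F
Why: Catalytic asymmetric Morita–Baylis–Hillman reaction forms C1–C10; the C1 configuration is catalyst‑controlled (α‑isocupreine is the pseudo‑enantiomer of β‑isocupreidine, which gives the R carbinols, so S is expected here), and the methylene lactone cannot turn over because its amine adduct has no α‑hydrogen to lose after an aldol step.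

Step 16
Reactants: 22 1,1,1,3,3,3‑hexafluoropropan‑2‑yl (3S,6E)‑6‑{[(tert‑butyldiphenylsilyl)oxy]methyl}‑3‑hydroxy‑2‑methylene‑7‑[(2R,3S)‑4‑methylene‑5‑oxo‑3‑(prop‑2‑yn‑1‑yl)tetrahydrofuran‑2‑yl]hept‑6‑enoate
Product: 23 1,1,1,3,3,3‑hexafluoropropan‑2‑yl (3S,6E)‑6‑{[(tert‑butyldiphenylsilyl)oxy]methyl}‑2‑methylene‑3‑[(2‑methylpropanoyl)oxy]‑7‑[(2R,3S)‑4‑methylene‑5‑oxo‑3‑(prop‑2‑yn‑1‑yl)tetrahydrofuran‑2‑yl]hept‑6‑enoate
Conditions: isobutyryl chloride, pyridine, CH2Cl2, 0 °C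
Reagents that add atoms: isobutyryl chloride, CC(C)C(Cl)=O
Why: O‑acylation of the secondary allylic alcohol with retention at C1; no 4‑(dimethylamino)pyridine is used, to avoid SN2' isomerisation of the allylic ester.

Step 17
Reactants: 23 1,1,1,3,3,3‑hexafluoropropan‑2‑yl (3S,6E)‑6‑{[(tert‑butyldiphenylsilyl)oxy]methyl}‑2‑methylene‑3‑[(2‑methylpropanoyl)oxy]‑7‑[(2R,3S)‑4‑methylene‑5‑oxo‑3‑(prop‑2‑yn‑1‑yl)tetrahydrofuran‑2‑yl]hept‑6‑enoate
Product: 24 (3S,6E)‑6‑{[(tert‑butyldiphenylsilyl)oxy]methyl}‑2‑methylene‑3‑[(2‑methylpropanoyl)oxy]‑7‑[(2R,3S)‑4‑methylene‑5‑oxo‑3‑(prop‑2‑yn‑1‑yl)tetrahydrofuran‑2‑yl]hept‑6‑enoic acid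
Conditions: Me3SnOH, ClCH2CH2Cl, 50 °C; 1 M HCl work‑up
Reagents that add atoms: trimethyltin hydroxide, C[Sn](C)(C)O
Why: Chemoselective hydrolysis with trimethyltin hydroxide; the hexafluoroisopropyl ester is an activated ester and should be cleaved well before the isobutyrate or the lactone.

Step 18
Reactants: 24 (3S,6E)‑6‑{[(tert‑butyldiphenylsilyl)oxy]methyl}‑2‑methylene‑3‑[(2‑methylpropanoyl)oxy]‑7‑[(2R,3S)‑4‑methylene‑5‑oxo‑3‑(prop‑2‑yn‑1‑yl)tetrahydrofuran‑2‑yl]hept‑6‑enoic acid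
Product: 26 15‑O‑(tert‑butyldiphenylsilyl) ether of the target (bridged butenolide on the ten‑membered ring, methylene lactone, C1 isobutyrate; 1S,6R,7S,8R), via eleven‑membered lactone 25 (not isolated)
Conditions: [RhCl(cod)]2 (2.5 mol %), (R,R)‑DIOP (5 mol %), ClCH2CH2Cl, 2 mM, slow addition of 24, 70 °C, until the alkyne is consumed; then second‑generation Hoveyda–Grubbs catalyst RuCl2(H2IMes)(=CH‑C6H4‑2‑OiPr) (10 mol %), 80 °C, argon stream
Reagents that add atoms: none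
Why: The carboxylic acid adds oxidatively to the rhodium–DIOP complex, the Rh–H so formed isomerises the terminal alkyne to the allene and hydrometalates it to a π‑allyl rhodium carboxylate, and C–O reductive elimination at the substituted allyl terminus C8 gives the branched allylic ester 25, after which the ruthenium alkylidene loads on the new vinyl group (C9) and closes onto the acrylate C10=CH2 with loss of ethene. The closest known reactions are the rhodium‑catalysed redox‑neutral coupling of terminal alkynes with carboxylic acids (including its macrolactonising and DIOP‑controlled enantioselective forms) and the ring‑closing metathesis of allyl acrylates to butenolides. The eleven‑membered lactone closes by intramolecular C–O bond formation at the branched position under high dilution, and the butenolide closes by five‑ring metathesis, which in the same event turns the lactone into the ten‑membered carbocycle bridged at C8 and C10 and fixes the C9=C10 geometry. The only new stereocentre, C8, is set by the chiral diphosphine on rhodium (catalyst control next to C7). The step needs branched rather than linear C–O formation (inherent to this rhodium catalysis), reaction at the alkyne and not at the three alkenes (only the alkyne isomerises to an allene), and metathesis only between the vinyl group and the acrylate. The substrate secures the last point, because closure of C9 onto C5 would give a trans‑fused bicyclo[3.3.0] system (C5 and C8 are trans on the lactone) and closure onto C13 would give a cyclobutene.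

Step 19
Reactants: 26 15‑O‑(tert‑butyldiphenylsilyl) ether of the target
Product: 27 target CNP0322767.4, (1S,6R,7S,8R) in the numbering above
Conditions: HF·pyridine, pyridine, THF, 0 °C to rt
Reagents that add atoms: none
Why: Fluoride cleavage of the primary allylic silyl ether under buffered acidic conditions, to which the two lactones and the isobutyrate should be stable.

**Compound list**

1 | (S)‑5‑(hydroxymethyl)furan‑2(5H)‑one | O=C1C=C[C@@H](CO)O1 | starting material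
2 | (S)‑5‑{[(tert‑butyldimethylsilyl)oxy]methyl}furan‑2(5H)‑one | O=C1C=C[C@@H](CO[Si](C)(C)C(C)(C)C)O1 | intermediate
3 | trimethylsilyl ketene acetal of 4 (2‑trimethylsilyloxy‑4,5‑dihydrofuran, 4,5‑trans) | C[Si](C)(C)OC1=C[C@H](CC=C)[C@@H](CO[Si](C)(C)C(C)(C)C)O1 | intermediate (not isolated)
4 | (4S,5S)‑4‑allyl‑5‑{[(tert‑butyldimethylsilyl)oxy]methyl}dihydrofuran‑2(3H)‑one | O=C1C[C@H](CC=C)[C@@H](CO[Si](C)(C)C(C)(C)C)O1 | intermediate
5 | lithium enolate of 4 | [Li]OC1=C[C@H](CC=C)[C@@H](CO[Si](C)(C)C(C)(C)C)O1 | intermediate (not isolated)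
6 | (3R,4S,5S)‑4‑allyl‑5‑{[(tert‑butyldimethylsilyl)oxy]methyl}‑3‑[(dimethylamino)methyl]dihydrofuran‑2(3H)‑one | O=C1[C@@H](CN(C)C)[C@H](CC=C)[C@@H](CO[Si](C)(C)C(C)(C)C)O1 | intermediate
7 | secondary ozonide (1,2,4‑trioxolane, both epimers at the ozonide carbon) of 6, as the ammonium trifluoroacetate | O=C1[C@@H](C[NH+](C)C)[C@H](CC2OCOO2)[C@@H](CO[Si](C)(C)C(C)(C)C)O1.[O-]C(=O)C(F)(F)F | intermediate (not isolated)
8 | (3R,4S,5S)‑5‑{[(tert‑butyldimethylsilyl)oxy]methyl}‑3‑[(dimethylamino)methyl]‑4‑(2‑oxoethyl)dihydrofuran‑2(3H)‑one | O=C1[C@@H](CN(C)C)[C@H](CC=O)[C@@H](CO[Si](C)(C)C(C)(C)C)O1 | intermediate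
9 | (3R,4S,5S)‑5‑{[(tert‑butyldimethylsilyl)oxy]methyl}‑3‑[(dimethylamino)methyl]‑4‑(prop‑2‑yn‑1‑yl)dihydrofuran‑2(3H)‑one | O=C1[C@@H](CN(C)C)[C@H](CC#C)[C@@H](CO[Si](C)(C)C(C)(C)C)O1 | intermediate
10 | (3R,4S,5S)‑3‑[(dimethylamino)methyl]‑5‑(hydroxymethyl)‑4‑(prop‑2‑yn‑1‑yl)dihydrofuran‑2(3H)‑one | O=C1[C@@H](CN(C)C)[C@H](CC#C)[C@@H](CO)O1 | intermediate
11 | (2S,3S,4R)‑4‑[(dimethylamino)methyl]‑5‑oxo‑3‑(prop‑2‑yn‑1‑yl)tetrahydrofuran‑2‑carbaldehyde | O=C1[C@@H](CN(C)C)[C@H](CC#C)[C@@H](C=O)O1 | intermediate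
12 | 2‑(3‑chloropropyl)‑1,3‑dioxolane | ClCCCC1OCCO1 | starting material
13 | [3‑(1,3‑dioxolan‑2‑yl)propyl]triphenylphosphonium iodide | [I-].C1COC(CCC[P+](c2ccccc2)(c2ccccc2)c2ccccc2)O1 | intermediate
14 | [3‑(1,3‑dioxolan‑2‑yl)propylidene]triphenylphosphorane | C1COC(CCC=P(c2ccccc2)(c2ccccc2)c2ccccc2)O1 | intermediate (not isolated)
15 | 4‑(1,3‑dioxolan‑2‑yl)‑2‑(triphenyl‑λ5‑phosphanylidene)butanal | O=CC(CCC1OCCO1)=P(c1ccccc1)(c1ccccc1)c1ccccc1 | intermediate
16 | (E)‑4‑(1,3‑dioxolan‑2‑yl)‑2‑{[(2S,3S,4R)‑4‑[(dimethylamino)methyl]‑5‑oxo‑3‑(prop‑2‑yn‑1‑yl)tetrahydrofuran‑2‑yl]methylidene}butanal | O=C1[C@@H](CN(C)C)[C@H](CC#C)[C@@H](/C=C(/C=O)CCC2OCCO2)O1 | intermediate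
17 | (3R,4S,5S)‑3‑[(dimethylamino)methyl]‑5‑[(1E)‑4‑(1,3‑dioxolan‑2‑yl)‑2‑(hydroxymethyl)but‑1‑en‑1‑yl]‑4‑(prop‑2‑yn‑1‑yl)dihydrofuran‑2(3H)‑one | O=C1[C@@H](CN(C)C)[C@H](CC#C)[C@@H](/C=C(/CO)CCC2OCCO2)O1 | intermediate
18 | (3R,4S,5S)‑5‑[(1E)‑2‑{[(tert‑butyldiphenylsilyl)oxy]methyl}‑4‑(1,3‑dioxolan‑2‑yl)but‑1‑en‑1‑yl]‑3‑[(dimethylamino)methyl]‑4‑(prop‑2‑yn‑1‑yl)dihydrofuran‑2(3H)‑one | O=C1[C@@H](CN(C)C)[C@H](CC#C)[C@@H](/C=C(/CO[Si](c2ccccc2)(c2ccccc2)C(C)(C)C)CCC2OCCO2)O1 | intermediate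
19 | N‑methyl quaternary ammonium iodide of 18 | [I-].O=C1[C@@H](C[N+](C)(C)C)[C@H](CC#C)[C@@H](/C=C(/CO[Si](c2ccccc2)(c2ccccc2)C(C)(C)C)CCC2OCCO2)O1 | intermediate (not isolated)
20 | (4S,5R)‑5‑[(1E)‑2‑{[(tert‑butyldiphenylsilyl)oxy]methyl}‑4‑(1,3‑dioxolan‑2‑yl)but‑1‑en‑1‑yl]‑3‑methylene‑4‑(prop‑2‑yn‑1‑yl)dihydrofuran‑2(3H)‑one | C=C1C(=O)O[C@H](/C=C(/CO[Si](c2ccccc2)(c2ccccc2)C(C)(C)C)CCC2OCCO2)[C@H]1CC#C | intermediate
21 | (4S,5R)‑5‑[(1E)‑2‑{[(tert‑butyldiphenylsilyl)oxy]methyl}‑5‑oxopent‑1‑en‑1‑yl]‑3‑methylene‑4‑(prop‑2‑yn‑1‑yl)dihydrofuran‑2(3H)‑one | C=C1C(=O)O[C@H](/C=C(/CO[Si](c2ccccc2)(c2ccccc2)C(C)(C)C)CCC=O)[C@H]1CC#C | intermediate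
22 | 1,1,1,3,3,3‑hexafluoropropan‑2‑yl (3S,6E)‑6‑{[(tert‑butyldiphenylsilyl)oxy]methyl}‑3‑hydroxy‑2‑methylene‑7‑[(2R,3S)‑4‑methylene‑5‑oxo‑3‑(prop‑2‑yn‑1‑yl)tetrahydrofuran‑2‑yl]hept‑6‑enoate | C=C1C(=O)O[C@H](/C=C(/CO[Si](c2ccccc2)(c2ccccc2)C(C)(C)C)CC[C@H](O)C(=C)C(=O)OC(C(F)(F)F)C(F)(F)F)[C@H]1CC#C | intermediate
23 | 3‑O‑isobutyryl derivative of 22 | C=C1C(=O)O[C@H](/C=C(/CO[Si](c2ccccc2)(c2ccccc2)C(C)(C)C)CC[C@H](OC(=O)C(C)C)C(=C)C(=O)OC(C(F)(F)F)C(F)(F)F)[C@H]1CC#C | intermediate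
24 | (3S,6E)‑6‑{[(tert‑butyldiphenylsilyl)oxy]methyl}‑2‑methylene‑3‑[(2‑methylpropanoyl)oxy]‑7‑[(2R,3S)‑4‑methylene‑5‑oxo‑3‑(prop‑2‑yn‑1‑yl)tetrahydrofuran‑2‑yl]hept‑6‑enoic acid (seco acid) | C=C1C(=O)O[C@H](/C=C(/CO[Si](c2ccccc2)(c2ccccc2)C(C)(C)C)CC[C@H](OC(=O)C(C)C)C(=C)C(=O)O)[C@H]1CC#C | intermediate
25 | eleven‑membered lactone: C14 carboxyl esterified by C8, which carries a vinyl group (C9); C10 keeps its exo‑methylene; all stereocentres arranged as in 26 | C=C1C(=O)O[C@@H]2/C=C(/CO[Si](c3ccccc3)(c3ccccc3)C(C)(C)C)CC[C@H](OC(=O)C(C)C)C(=C)C(=O)O[C@H](C=C)[C@@H]12 | intermediate (not isolated)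
26 | 15‑O‑(tert‑butyldiphenylsilyl) ether of the target | C=C1C(=O)O[C@@H]2/C=C(/CO[Si](c3ccccc3)(c3ccccc3)C(C)(C)C)CC[C@H](OC(=O)C(C)C)C3=C[C@@H](OC3=O)[C@@H]12 | intermediate
27 | CNP0322767.4, (1S,6R,7S,8R) | C=C1C(=O)O[C@@H]2/C=C(/CO)CC[C@H](OC(=O)C(C)C)C3=C[C@@H](OC3=O)[C@@H]12 | target

**Step count**

Total: 19 steps. Longest linear sequence: 17 steps (steps 1–7 and 10–19, from 1 to 27); the ylide branch (steps 8–9) adds two.

**Steps most likely to fail**

Step 18. The medium‑ring C–O closure may lose to oligomerisation, the ligand may be mismatched with C7 so that facial control at C8 is poor, or rhodium and phosphine residues may deactivate the ruthenium carbene in the same flask. Fallback, from 24: semihydrogenation of the alkyne (H2, Pd/CaCO3 poisoned with Pb(OAc)2, quinoline, EtOAc) should give the allyl seco acid F1. Allylic C–H oxidative macrolactonisation of F1 (Pd(OAc)2, 1,2‑bis(phenylsulfinyl)ethane, benzoquinone, CH2Cl2, 45 °C, high dilution) forms the O–C8 bond through a π‑allyl palladium carboxylate, so C8 is set by the substrate chelate instead of by a ligand. This gives 25, which is isolated and then cyclised in a separate flask with the second‑generation Hoveyda–Grubbs catalyst, returning to the route at 26.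

Step 15. The addition may be slow on this bulky aldehyde, a second aldehyde molecule may be consumed in dioxanone formation, and the facial control by the cinchona catalyst may be eroded. Fallback, from 21: the same acrylate with achiral 1,4‑diazabicyclo[2.2.2]octane in DMF should give 22 together with its C1 epimer F2. The two are diastereomers and are separated by chromatography, so the configuration at C1 is obtained by separation instead of by catalyst control; the route is rejoined at 22.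

Step 2. The allyl Grignard reagent may add to the lactone carbonyl (1,2‑addition) or deprotonate C6 in competition with conjugate addition. Fallback, from 2: Hosomi–Sakurai allylation (allyltrimethylsilane, TiCl4, CH2Cl2, −78 °C), in which a Lewis‑acid‑activated lactone is attacked by a non‑basic allylsilane anti to the C6 substituent, should give 4 directly.

**Further compounds**

F1 | step 18 | allyl seco acid: (3S,6E)‑6‑{[(tert‑butyldiphenylsilyl)oxy]methyl}‑2‑methylene‑3‑[(2‑methylpropanoyl)oxy]‑7‑[(2R,3S)‑3‑allyl‑4‑methylene‑5‑oxotetrahydrofuran‑2‑yl]hept‑6‑enoic acid | C=C1C(=O)O[C@H](/C=C(/CO[Si](c2ccccc2)(c2ccccc2)C(C)(C)C)CC[C@H](OC(=O)C(C)C)C(=C)C(=O)O)[C@H]1CC=C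
F2 | step 15 | (3R) epimer of 22 (C1 epimer) | C=C1C(=O)O[C@H](/C=C(/CO[Si](c2ccccc2)(c2ccccc2)C(C)(C)C)CC[C@@H](O)C(=C)C(=O)OC(C(F)(F)F)C(F)(F)F)[C@H]1CC#C
F0 | step 2 | none | none
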